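The product reaches half of the charge at 5.4 min in the gamma run, and half at the same time in the alpha run, though the charges differ 7.50-fold. So you should count in proportions.

| setting | eta | alpha | gamma | theta | delta |
|---|---|---|---|---|---|
| starting material | 0.200 M | 0.0800 M | 0.600 M | 0.200 M | 0.200 M |
| free catalyst | 0.00600 M | 0.00600 M | 0.00600 M | 0.00600 M | 0.00600 M |
| product |  |  |  | 0.100 M |  |
| time |  |  |  |  | 14 min |

- eta run (time / min: [product] / M): 0.22: 0.0074; 0.41: 0.0113; 0.78: 0.0224; 1.5: 0.0386; 2.8: 0.0659; 5.4: 0.0996
- alpha run (time / min: [product] / M): 0.22: 0.0032; 0.41: 0.0046; 0.78: 0.0094; 1.5: 0.0156; 2.8: 0.0259; 5.4: 0.0388
- gamma run (time / min: [product] / M): 0.22: 0.0200; 0.41: 0.0334; 0.78: 0.0641; 1.5: 0.1137; 2.8: 0.1921; 5.4: 0.2998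
- theta run (time / min: [product] / M): 0.22: 0.1070; 0.41: 0.1121; 0.78: 0.1203; 1.5: 0.1393; 2.8: 0.1625; 5.4: 0.2016

(scatter of a reading: 0.001 M)

- Overall: starting material -> product, with free catalyst as catalyst.
- Constant volume, constant temperature.
- An order is taken over about fifteen percent of the charge, up and down.

- reaction order in [starting material] at the outset, round the charge of the eta run, defined at two percent of the starting material turned into product (one fixed amount of product, the same in the runs compared)
- the alpha run starts with 0.120 M less of starting material than the eta run, and with no product. Compared where both hold the same amount of starting material, once fifteen percent of what the alpha run was charged with has turned into product, is the alpha run faster, slower or alike (within a tenth)?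
- product in the delta run at 14 min, as a share of the starting material charged

Take the log gain, the natural log of the charge over the starting material left, and the working rate, the log gain per minute, a pseudo-first-order constant. At 5.4 min the log gain is 0.692 in the gamma run and 0.689 in the eta run. Product at 1.5 min in the gamma and eta runs gives me an order of 0.983.

Start with the main step and a steady working rate. The gamma run shows 0.138 /min up to 2.8 min, which would put the delta run at 85.5 %.

Now add the fade. Over the next stretch of the gamma run the working rate reads 0.118 /min. Divide one rate by the other and time drops out, which gives the reach, the log gain over which the working rate falls by a factor of e: 2.22, read from these readings. I assume the reach holds steady. The starting rate is then 0.150 /min, and the delta run comes to 77.2 %, lower than the steady figure.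

Then the rest, the added product. The theta run's log gain of 0.709 stands near the eta run's, with a scatter of about 0.00996 in each, so I add nothing.

The reach also answers the comparison. Where the two runs hold the same amount, the eta run's log gain exceeds the alpha run's by the log of the charge ratio, whatever the amount. My estimate from that is a factor of 1.51, the alpha run faster than the eta run.

The forecast says order 0.96, faster, and 76 % within 72 % to 80 %. Its fade runs on the clock, as in “The sag therefore follows clock time”, where mine runs on log gain, and its figure stands lower than mine.

    free catalyst + starting material → product + free catalyst (27.66 /M/min)
    free catalyst + impurity → spent catalyst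
    2 free catalyst → 2 spent catalyst (5.214 /M/min)

The flask gives order 1.0 and 78.2 %, inside the forecast's ranges, and faster, as the forecast said. The reach of 2.22 gave 77.2 % for this delta run, and 1.51 for the alpha run over the eta run, where the flask gives 1.4. At the start of the delta run the impurity, 6.76 × 10⁻⁴ M, took free catalyst at once, leaving 0.00532 M. From then on the catalytic step made product while free catalyst paired off into spent catalyst, with 0.00300 M still free at 14 min.

The data were computed with constants of no real substance; the scatter is artificial.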